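**Retrosynthetic overview**
1. The target (filixic acid PBB) is cut at its two C–CH2–C bridges on aromatic ring B: last the bridge to the propanoyl-filicinic ring C, before it the bridge to the butanoyl-filicinic ring A (Mannich base / enone-methide couplings).
2. Each of the three acylated six-membered rings is cut to a cyclopentane-1,2,4-trione plus an acyldiazomethane: a one-carbon ring expansion by 1,2-acyl shift that makes the ring and the C–acyl bond together.
3. 3,3-Dimethylcyclopentane-1,2,4-trione comes from 3-methylbutan-2-one and dimethyl oxalate (Claisen–Dieckmann); the acyldiazomethanes come from the acid chlorides and Me3SiCHN2.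
4. Ring order: five-membered trione, then rings A and C (expansion) and ring B (expansion, then aromatisation), then bridge A–B, then bridge B–C.

Assumption: the target has no stereocentre and no stereogenic double bond, so it is achiral and is made as the tautomer drawn in the given SMILES; cyclopentane-1,2,4-trione is taken as a catalogue compound.

**Route**

Step 1
Reactants: 1 3-methylbutan-2-one; 2 dimethyl oxalate
Product: 4 3,3-dimethylcyclopentane-1,2,4-trione, via methoxalyl trione 3 (not isolated)
Conditions: NaOMe (3.3 equiv), 2 (2.1 equiv), MeOH–toluene, 0 °C → reflux, 3 h; then 40% aq H3PO4, 100 °C, 2 h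
Reagents that add atoms: none
Why: A double Claisen condensation (methyl group first, then Dieckmann-type closure at the isopropyl CH) is driven by the acidic C5–H2 of the trione, which is oxalylated once more in the flask, and hot aqueous acid then removes that extra methoxalyl group by retro-Claisen hydrolysis, as in the standard preparation of 3-methylcyclopentane-1,2,4-trione from butan-2-one; no stereocentre is formed.

Step 2
Reactants: 5 butanoyl chloride; 6 (trimethylsilyl)diazomethane
Product: 7 1-diazopentan-2-one
Conditions: 6 (2 M in hexanes, 2 equiv), MeCN–THF 1:1, 0 °C → rt, 12 h; evaporate, SiO2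
Reagents that add atoms: none
Why: Acylation of the diazo carbon of 6 by the acid chloride with loss of the silyl group as Me3SiCl (Arndt–Eistert-type diazoketone synthesis); no stereocentre is formed.

Step 3
Reactants: 8 propanoyl chloride; 6 (trimethylsilyl)diazomethane
Product: 9 1-diazobutan-2-one
Conditions: 6 (2 M in hexanes, 2 equiv), MeCN–THF 1:1, 0 °C → rt, 12 h; evaporate, SiO2
Reagents that add atoms: none
Why: Same Arndt–Eistert-type acylation of the diazo carbon as in step 2; no stereocentre is formed.

Step 4
Reactants: 4 3,3-dimethylcyclopentane-1,2,4-trione; 7 1-diazopentan-2-one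
Product: 10 2-butanoyl-3,5-dihydroxy-4,4-dimethylcyclohexa-2,5-dien-1-one (butyrylfilicinic acid, ring A)
Conditions: Sc(OTf)3 (20 mol %), 7 (1.3 equiv, added over 2 h), CH2Cl2, −20 °C → rt
Reagents that add atoms: none
Why: Proposed new method: formal insertion of an acyl carbene into the C1–C2 bond of the vicinal dione of 4; Sc(OTf)3 chelates the enol oxygen on C1 and the C2 carbonyl and so activates C2, the only non-enolised ketone, the diazo carbon of 7 adds to C2, and in the diazonium alkoxide the electron-rich enol (acyl) carbon C1 migrates to the diazo carbon with loss of N2 in preference to the hindered, acceptor-substituted quaternary C3 (1,2-acyl shift, one-carbon ring expansion), after which the 2-acylcyclohexane-1,3,5-trione enolises to 10 and is inert to further diazoketone; closest known reaction type: Lewis-acid-catalysed Tiffeneau–Demjanov/Roskamp-type homologation of ketones, isatins and vicinal tricarbonyls (indane-1,2,3-trione to 2-hydroxy-1,4-naphthoquinone) with diazoalkanes and diazo esters, here extended to an acyldiazomethane as the one-carbon unit and a cyclopentane-1,2,4-trione as the substrate; no stereocentre is formed.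

Step 5
Reactants: 4 3,3-dimethylcyclopentane-1,2,4-trione; 9 1-diazobutan-2-one
Product: 11 3,5-dihydroxy-4,4-dimethyl-2-propanoylcyclohexa-2,5-dien-1-one (propionylfilicinic acid, ring C)
Conditions: Sc(OTf)3 (20 mol %), 9 (1.3 equiv, added over 2 h), CH2Cl2, −20 °C → rt
Reagents that add atoms: none
Why: Proposed new method: the same Sc(OTf)3-catalysed addition of the diazo carbon to C2 of 4 followed by 1,2-shift of the enol (acyl) carbon C1 with loss of N2 as in step 4, now delivering the propanoyl-bearing ring carbon; closest known reaction type: Lewis-acid-catalysed Tiffeneau–Demjanov/Roskamp-type diazo homologation of ketones and vicinal polycarbonyl compounds; no stereocentre is formed.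

Step 6
Reactants: 12 cyclopentane-1,2,4-trione; 7 1-diazopentan-2-one
Product: 13 1-(2,4,6-trihydroxyphenyl)butan-1-one (butyrylphloroglucinol, ring B)
Conditions: Sc(OTf)3 (20 mol %), 7 (1.3 equiv, added over 2 h), CH2Cl2–MeCN 4:1, −20 °C → rt
Reagents that add atoms: none
Why: Proposed new method: the same ring expansion on the parent trione, where the diazo carbon adds to a carbonyl of the vicinal dione and the oxygen-bearing enol (acyl) carbon migrates in preference to the acceptor-flanked CH2, and the 2-butanoylcyclohexane-1,3,5-trione so formed tautomerises at once to the aromatic triol, which makes the shift irreversible; closest known reaction type: Lewis-acid-catalysed Tiffeneau–Demjanov/Roskamp-type diazo homologation of cyclic vicinal polycarbonyl compounds with acyl migration; no stereocentre is formed.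

Step 7
Reactants: 10 butyrylfilicinic acid; 13 butyrylphloroglucinol; 14 N,N-dimethylmethyleneiminium iodide (Eschenmoser's salt)
Product: 16 2-butanoyl-6-[(3-butanoyl-2,4,6-trihydroxyphenyl)methyl]-3,5-dihydroxy-4,4-dimethylcyclohexa-2,5-dien-1-one, via Mannich base 15 (not isolated)
Conditions: 10, 14 (1.05 equiv), MeCN, 0 °C → rt, 1 h; then 13 (3 equiv), NaOAc (1.1 equiv), MeOH, 50 °C, 3 h
Reagents that add atoms: none
Why: Mannich reaction at C6, the only free nucleophilic ring carbon of 10, then buffered elimination of Me2NH to the 6-methylene trione (enone methide) and Friedel–Crafts-type conjugate addition of the electron-rich ring of 13, whose two free positions are equivalent and whose excess suppresses the second alkylation; no stereocentre is formed.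

Step 8
Reactants: 11 propionylfilicinic acid; 14 N,N-dimethylmethyleneiminium iodide; 16 ring A–CH2–ring B dimer
Product: 18 2-butanoyl-6-[[3-butanoyl-5-[(2,4-dihydroxy-3,3-dimethyl-6-oxo-5-propanoylcyclohexa-1,4-dien-1-yl)methyl]-2,4,6-trihydroxyphenyl]methyl]-3,5-dihydroxy-4,4-dimethylcyclohexa-2,5-dien-1-one (target), via Mannich base 17 (not isolated)
Conditions: 11 (1.2 equiv), 14 (1.2 equiv), MeCN, 0 °C → rt, 1 h; then 16 (1.0 equiv), NaOAc (1.3 equiv), MeOH, 40 °C, 4 h
Reagents that add atoms: none
Why: The same Mannich / enone-methide sequence on 11, with the methide trapped by the single remaining free carbon of ring B in 16 under mild buffered conditions that limit retro-Michael exchange of the bridge already in place; no stereocentre is formed.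

**Compound list**
1 | 3-methylbutan-2-one | CC(C)C(C)=O | starting material
2 | dimethyl oxalate | COC(=O)C(=O)OC | starting material
3 | methyl 2-(4,4-dimethyl-2,3,5-trioxocyclopentyl)-2-oxoacetate (5-methoxalyl derivative of 4) | COC(=O)C(=O)C1C(=O)C(=O)C(C)(C)C1=O | intermediate
4 | 3,3-dimethylcyclopentane-1,2,4-trione (enolised; keto form drawn) | CC1(C)C(=O)CC(=O)C1=O | intermediate
5 | butanoyl chloride | CCCC(Cl)=O | starting material
6 | (trimethylsilyl)diazomethane | C[Si](C)(C)C=[N+]=[N-] | starting material
7 | 1-diazopentan-2-one | CCCC(=O)C=[N+]=[N-] | intermediate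
8 | propanoyl chloride | CCC(Cl)=O | starting material
9 | 1-diazobutan-2-one | CCC(=O)C=[N+]=[N-] | intermediate
10 | 2-butanoyl-3,5-dihydroxy-4,4-dimethylcyclohexa-2,5-dien-1-one | CCCC(=O)C1=C(O)C(C)(C)C(O)=CC1=O | intermediate
11 | 3,5-dihydroxy-4,4-dimethyl-2-propanoylcyclohexa-2,5-dien-1-one | CCC(=O)C1=C(O)C(C)(C)C(O)=CC1=O | intermediate
12 | cyclopentane-1,2,4-trione (enolised; keto form drawn) | O=C1CC(=O)C(=O)C1 | starting material
13 | 1-(2,4,6-trihydroxyphenyl)butan-1-one | CCCC(=O)c1c(O)cc(O)cc1O | intermediate
14 | N,N-dimethylmethyleneiminium iodide | C=[N+](C)C.[I-] | starting material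
15 | 2-butanoyl-6-[(dimethylamino)methyl]-3,5-dihydroxy-4,4-dimethylcyclohexa-2,5-dien-1-one (present as its hydroiodide) | CCCC(=O)C1=C(O)C(C)(C)C(O)=C(CN(C)C)C1=O | intermediate
16 | 2-butanoyl-6-[(3-butanoyl-2,4,6-trihydroxyphenyl)methyl]-3,5-dihydroxy-4,4-dimethylcyclohexa-2,5-dien-1-one | CCCC(=O)C1=C(O)C(C)(C)C(O)=C(Cc2c(O)cc(O)c(C(=O)CCC)c2O)C1=O | intermediate
17 | 6-[(dimethylamino)methyl]-3,5-dihydroxy-4,4-dimethyl-2-propanoylcyclohexa-2,5-dien-1-one (present as its hydroiodide) | CCC(=O)C1=C(O)C(C)(C)C(O)=C(CN(C)C)C1=O | intermediate
18 | 2-butanoyl-6-[[3-butanoyl-5-[(2,4-dihydroxy-3,3-dimethyl-6-oxo-5-propanoylcyclohexa-1,4-dien-1-yl)methyl]-2,4,6-trihydroxyphenyl]methyl]-3,5-dihydroxy-4,4-dimethylcyclohexa-2,5-dien-1-one | CCCC(=O)C1=C(O)C(C)(C)C(O)=C(Cc2c(O)c(CC3=C(O)C(C)(C)C(O)=C(C(=O)CC)C3=O)c(O)c(C(=O)CCC)c2O)C1=O | target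

**Totals**
Total step count: 8. Longest linear sequence: 4 steps (step 1, step 4, step 7, step 8).

**Steps most likely to fail**

Step 4 (the proposed new ring expansion; step 5 is the same reaction). The diazonium alkoxide may instead shift the quaternary carbon C3, close to an epoxide, or the acidic enol may simply be O-alkylated by the diazoketone. The fallback uses known chemistry, sets out from 13 and comes back at 10. It is the classical dearomatising C,C-dimethylation of an acylphloroglucinol (MeI 2.5 equiv, NaOMe 3 equiv, MeOH, 0 °C → rt), which puts both methyl groups on one ring carbon and gives 10 directly. If step 5 fails too, 11 is reached the same way: acylation of benzene-1,3,5-triol F4 (made as told under step 6) with 8 (AlCl3, PhNO2–CH2Cl2) gives 1-(2,4,6-trihydroxyphenyl)propan-1-one F1, and the same methylation of F1 comes back at 11. This path also makes step 1 unnecessary.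

Step 6 (the new ring expansion on the parent trione). Here the competing migration of the ring CH2 would give a 1,2,4-trioxygenated ring, and 12 is the more acidic and less soluble substrate. The fallback uses known chemistry, sets out from 5 and comes back at 13. Benzene F2 (bought) is borylated three times under steric control ([Ir(OMe)(cod)]2, 4,4'-di-tert-butyl-2,2'-bipyridine, excess B2pin2, 80 °C) to 1,3,5-tris(4,4,5,5-tetramethyl-1,3,2-dioxaborolan-2-yl)benzene F3, which is freed from the 1,4-bis-boronate by crystallisation. Oxidation of F3 (H2O2, NaOH, THF–water, 0 °C) gives benzene-1,3,5-triol F4. Friedel–Crafts acylation of F4 with 5 (AlCl3, PhNO2–CH2Cl2, 0 °C → rt) gives 13.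

Step 8 (last bridge). On warming, the bridge already present in 16 can open by retro-Michael reaction and exchange partners, which would give mixtures of the symmetric trimers. The fallback reverses the roles of the partners, sets out from 16 and comes back at 18. The free carbon of ring B in 16 is aminomethylated with 14 (MeCN, 0 °C) to 2-butanoyl-6-[[3-butanoyl-5-[(dimethylamino)methyl]-2,4,6-trihydroxyphenyl]methyl]-3,5-dihydroxy-4,4-dimethylcyclohexa-2,5-dien-1-one F5. F5 is then added to the preformed sodium enolate of 11 (NaH, THF, 0 °C → rt). The ortho-quinone methide released from the phenolic Mannich base is trapped at C6 of 11 at low temperature (known C-alkylation of 1,3-dicarbonyl compounds by phenolic Mannich bases) and gives 18.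

**Further compounds**
F1 | step 4 | 1-(2,4,6-trihydroxyphenyl)propan-1-one | CCC(=O)c1c(O)cc(O)cc1O
F2 | step 6 | benzene (bought) | c1ccccc1
F3 | step 6 | 1,3,5-tris(4,4,5,5-tetramethyl-1,3,2-dioxaborolan-2-yl)benzene | CC1(C)OB(OC1(C)C)c1cc(B2OC(C)(C)C(C)(C)O2)cc(B2OC(C)(C)C(C)(C)O2)c1
F4 | step 6 | benzene-1,3,5-triol | Oc1cc(O)cc(O)c1
F5 | step 8 | 2-butanoyl-6-[[3-butanoyl-5-[(dimethylamino)methyl]-2,4,6-trihydroxyphenyl]methyl]-3,5-dihydroxy-4,4-dimethylcyclohexa-2,5-dien-1-one | CCCC(=O)C1=C(O)C(C)(C)C(O)=C(Cc2c(O)c(CN(C)C)c(O)c(C(=O)CCC)c2O)C1=O
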